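## Structural features

Selaginellin F is built on ring A, a benzene with four contiguous substituents: C5 carries CH2OH, C6 the (4-hydroxyphenyl)ethynyl group, C1 the methide carbon Cm, and C2 the 2,4-dihydroxyphenyl ring B; C3 and C4 carry hydrogen. Cm is the exocyclic carbon of a para-quinone methide (a fuchsone). It bears a 4-hydroxyphenyl group and is double-bonded to a cyclohexa-2,5-dienone that is the oxidised form of a second, identical 4-hydroxyphenyl group. The dienone is symmetrical, so the Cm=C bond has no E/Z isomerism and the molecule has no stereocentre; no stereochemical relationship has to be set. The fragile parts are: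

- the quinone methide, an electrophile at Cm that can take up nucleophiles by 1,6-addition, including the ortho hydroxyl of ring B;
- the diarylalkyne that sits ortho to Cm;
- the benzylic alcohol;
- five free phenols.

The real difficulty is the congestion around C1: a tetrasubstituted carbon flanked by an ortho aryl ring and an ortho alkyne, next to a biaryl bond that must be formed at a doubly ortho-substituted position. The key step uses the fact that Cm and the ortho oxygen of ring B lie on either side of the C2–ring B bond. Joined as an aryl ester they form, with C1, C2 and two carbons of ring B, a six-membered lactone (a 6H-benzo[c]chromen-6-one). The ester holds ring B in place for an intramolecular arylation, and its carbonyl carbon is Cm at the oxidation level that accepts exactly two aryl nucleophiles.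

## Logic of the disconnections

**21 to 19.** The Cm=C double bond of the quinone methide and the six free hydroxyls are traced back to the triaryl carbinol 19 (through 20). The fuchsone is the anhydro form of a para-hydroxytrityl alcohol, so the most reactive function can be produced last from a stable sp3 carbon. All phenols are masked as methoxymethyl acetals and the benzylic alcohol as a silyl ether, so one acid treatment removes every protecting group and ionises the carbinol. The demand on the forward step is an acid mild enough for the alkyne and the benzylic alcohol, and release of the product without closure of the ring B ortho hydroxyl onto Cm.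

**19 to 16 and 13.** Both Cm–aryl bonds are cut. The two aryl groups are identical, so one nucleophile (17, made from 13) is used twice, and Cm becomes the carbonyl carbon of the lactone in 16. Opening the lactone also frees the ortho hydroxyl of ring B, so no separate deprotection is needed there. The demand is a first addition to the flat lactone carbonyl, collapse to the ketone 18, and a second addition to a hindered ketone without attack on the alkyne or the silyl ether.

**16 to 11 and 15.** The C6–C(sp) bond is cut. An aryl bromide ortho to a carbonyl group is activated for oxidative addition, and the linear alkyne is the smallest substituent that can be put into that slot. The demand is coupling at a bromide with two ortho neighbours under a base that does not open the aryl ester.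

**15 to 14 to 13 to 12.** The C(sp)–Si bond, the aryl–C(sp) bond and the acetal C–O bond are cut in turn. The gain is that 13 serves twice, as the precursor of 15 and as the source of 17, which saves one protection step. The demand is only routine coupling and protodesilylation.

**11 to 10.** The C2–ring B biaryl bond is cut while the ester is kept. The biaryl bond is the only bond of the lactone ring that is hard to make, and the ester turns a crowded intermolecular coupling into a ring closure. The gain is the separation of ring B from ring A. The demand is oxidative addition at the iodide and not at the bromide, C–H cleavage para and not ortho to the acetal oxygen, and survival of the aryl ester.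

**10 to 6 and 8; 8 to 7.** The ester C–O bond is cut. The demand is activation of an acid with two ortho halogens under conditions that spare the silyl ether (9 is made without release of HCl). Compound 8 comes from the symmetrical diol 7 by a single alkylation.

**6 to 4 to 3 to 2 to 1.** The O–Si bond (through 5), the benzylic C–O bond, the benzylic C–Br bond and the C–I bond are removed in turn. In 1 the carboxyl group is both the future Cm and the directing group that places iodine on the only open ortho carbon; the bromine is the future alkyne site and the methyl group the future CH2OH. The benzylic bromide is hydrolysed directly to the alcohol, which avoids an acetate detour. The demand is that iodination and radical bromination are done before any electron-rich ring or acetal is present.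

## Other disconnections considered

**Alternative 1:** The cut removes the C6–C(sp) bond and the C1–Cm bond together. Ring A becomes an aryne across C1–C6, with an ether oxygen on C2 as regiochemical director and as placeholder for ring B.

- Forward key step: the iodo arenesulfonate A2 is treated with iPrMgCl. Iodine–magnesium exchange and loss of sulfonate generate the aryne, the alkynylmagnesium chloride A4 (from 15) adds at C6, and the arylmagnesium left at C1 is trapped by the diaryl ketone A3 to give the carbinol A1.
- In favour: two skeletal bonds in one flask, no transition metal and no discrimination between two halogens. Cm arrives with both aryl groups already attached, so no double addition to a congested carbonyl is needed. On bonds formed per step it is better than the chosen plan, and on the formation of the quaternary centre it is at least its equal.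
- Against: alkynylmagnesium reagents are among the weakest nucleophiles toward arynes, and the attack must occur at the aryne carbon next to the CH2O substituent. The arylmagnesium at C1 is flanked by the ether and the new alkyne and has to add to an electron-rich, poorly electrophilic ketone, with simple protonation as the likely competing outcome. Ring B is still missing in A1. Its introduction needs oxidative removal of the benzyl-type ether, triflation and an untethered cross-coupling at a carbon ortho to a triarylcarbinol, which is the most hindered biaryl bond formation of the whole problem.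
- Comparison: the chosen plan makes that bond inside a ring while C1 carries only a flat carbonyl group. In step count the alternative needs about four steps after A1 against three after 11, and A2 should take about as many steps as 10. It is therefore not shorter, and its key step rests on two marginal additions.

**Alternative 2:** The cut removes the C1–Cm bond and the bond between the two future alkyne carbons. Ring A carries an iodide at C1 and a formyl group at C6, and ring B is already in place.

- Forward key step: Larock indenone annulation of the iodo aldehyde A6 with the symmetrical diarylacetylene A7 (Pd(OAc)2, NaOAc, n-Bu4NCl). The arylpalladium at C1 adds across the alkyne and the vinylpalladium adds to the formyl group, closing the five-membered ring of the indenone A5.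
- In favour: the annulation has no regiochemical question because A7 is symmetrical. Both aryl groups of A7 end up in the target. Ring B is attached early by an ordinary intermolecular coupling at an uncrowded stage. On these points it is the equal of the chosen plan or better, since it needs neither C–H site selectivity nor an iodide/bromide distinction.
- Against: the indenone must then be cut open at its tetrasubstituted C2=C3 bond to the triketone A8. Ozone or similar oxidants would meet five electron-rich acetal-protected rings. In A8 the 1,2-diketone must be turned into the alkyne while the third ketone is kept for the addition of 17. This is a redox-heavy sequence of at least four to five steps with difficult chemoselectivity among three carbonyl groups.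
- Comparison: in the chosen plan the bromide maps directly onto the alkyne and the lactone carbonyl directly onto Cm, with no oxidation-state detour. The alternative is longer and mechanistically less secure after its (reliable) key step.

**Alternative 3:** The cut dissolves ring A into three alkynes, with C1–C2, C3–C4 and C5–C6 as the bonds to be formed.

- Forward key step: RhCl(PPh3)3 cyclotrimerises the triyne A10, in which an aryl propiolate ester and a silyl ether tether hold the three alkynes. This closes ring A, the six-membered lactone and a five-membered oxasilole at once, giving A9.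
- In favour: three carbon–carbon bonds and three rings in one step, clearly ahead of the chosen key step in bonds and rings formed. The regiochemistry is fixed entirely by the tethers, so there is no site-selectivity question. The silicon tether protects the CH2O group at the same time. A9 is a close relative of 11 and would meet the same endgame with 17.
- Against: A10 is fragile and long to make. It combines an aryl ester of a silylpropiolic acid (a strong acyl donor and Michael acceptor with a labile Si–C(sp) bond) with an ortho-ethynylphenol unit that is prone to close to a benzofuran. The ester tether prefers the conformation that keeps the alkynes apart. After the key step the C6–Si bond of A9 must still be turned into the C6–alkyne bond, by ipso-iododesilylation of an electron-poor, hindered arylsilane followed by coupling with 15, or by a silicon-based cross-coupling. This costs at least two steps where the chosen route needs one.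
- Comparison: the alternative wins on regiochemical certainty and on complexity gained in the key step. The chosen plan wins on access to the precursor (six steps from commercial materials, all robust), on the stability of its intermediates, and on the direct use of the bromide.

Key step: step 7

Assumption: the target is taken as the open quinone methide drawn above; the ring-closed 6H-benzo[c]chromene isomer, which 1,6-addition of the ring B ortho hydroxyl to Cm would give, is treated as a possible by-product of the last step.

## Route

Step 1
Reactants: 1 2-bromo-3-methylbenzoic acid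
Product: 2 2-bromo-6-iodo-3-methylbenzoic acid
Conditions: Pd(OAc)2 (5 mol%), PhI(OAc)2 (0.75 equiv), I2 (0.75 equiv), DMF, 100 °C, dark
Reagents that add atoms: iodine, [I][I]
Why: Carboxylate-directed C–H iodination: the carboxylate delivers divalent palladium to the only free ortho C–H (the other ortho carbon carries bromine), and acetyl hypoiodite formed in the flask oxidises the palladacycle and transfers iodine; no zerovalent palladium is involved, so the carbon–bromine bond is not touched.

Step 2
Reactants: 2 2-bromo-6-iodo-3-methylbenzoic acid
Product: 3 2-bromo-3-(bromomethyl)-6-iodobenzoic acid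
Conditions: NBS (1.05 equiv), AIBN (5 mol%), PhCl, 85 °C
Reagents that add atoms: N-bromosuccinimide, O=C1CCC(=O)N1Br
Why: Wohl–Ziegler benzylic bromination; the methyl group holds the only benzylic hydrogens, the flanking bromine slows a second bromination, and at this stage there is no electron-rich ring or acetal that could be brominated instead.

Step 3
Reactants: 3 2-bromo-3-(bromomethyl)-6-iodobenzoic acid
Product: 4 2-bromo-3-(hydroxymethyl)-6-iodobenzoic acid
Conditions: K2CO3 (3 equiv), H2O/1,4-dioxane (1:1), 90 °C; then HCl aq. to pH 2
Reagents that add atoms: water, O
Why: Hydrolysis of a primary benzylic bromide by nucleophilic substitution; the carboxylate between two ortho halogens is a poor nucleophile, the new alcohol is meta to it so no lactone can form, and aryl halides are inert to aqueous carbonate.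

Step 4
Reactants: 4 2-bromo-3-(hydroxymethyl)-6-iodobenzoic acid
Product: 6 2-bromo-3-{[(tert-butyldimethylsilyl)oxy]methyl}-6-iodobenzoic acid, via bis-silylated silyl ester 5 (not isolated)
Conditions: TBSCl (2.5 equiv), imidazole (5 equiv), DMF, rt; then K2CO3, MeOH/THF/H2O, 0 °C → rt; citric acid aq. to pH 4
Reagents that add atoms: tert-butyldimethylsilyl chloride, CC(C)(C)[Si](C)(C)Cl
Why: Silylation of alcohol and acid followed by selective cleavage of the silyl ester, which is attacked at silicon and therefore does not feel the hindrance at the carbonyl group; the primary alkyl silyl ether is stable to carbonate in methanol and to the mildly acidic work-up.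

Step 5
Reactants: 7 resorcinol
Product: 8 3-(methoxymethoxy)phenol
Conditions: MOMCl (1.0 equiv), i-Pr2NEt (1.2 equiv), MeCN, 0 °C → rt; 7 in threefold excess
Reagents that add atoms: chloromethyl methyl ether, COCCl
Why: O-Alkylation of a symmetrical diol with the diol in excess, which suppresses the bis-acetal; unreacted 7 is washed out with water.

Step 6
Reactants: 6 2-bromo-3-{[(tert-butyldimethylsilyl)oxy]methyl}-6-iodobenzoic acid; 8 3-(methoxymethoxy)phenol
Product: 10 3-(methoxymethoxy)phenyl 2-bromo-3-{[(tert-butyldimethylsilyl)oxy]methyl}-6-iodobenzoate, via acid chloride 9 (not isolated)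
Conditions: 1-chloro-N,N,2-trimethylprop-1-en-1-amine (1.2 equiv), CH2Cl2, 0 °C → rt; then 8 (1.2 equiv), Et3N (2 equiv), DMAP (0.2 equiv), rt → 40 °C
Reagents that add atoms: none
Why: The chloro-enamine converts the acid into its chloride without releasing HCl, so the silyl ether and later the acetal are safe; DMAP-catalysed acylation of the phenol through the acylpyridinium ion then overcomes the two ortho halogens.

Step 7
Reactants: 10 3-(methoxymethoxy)phenyl 2-bromo-3-{[(tert-butyldimethylsilyl)oxy]methyl}-6-iodobenzoate
Product: 11 7-bromo-8-{[(tert-butyldimethylsilyl)oxy]methyl}-3-(methoxymethoxy)-6H-benzo[c]chromen-6-one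
Conditions: Pd(OAc)2 (5 mol%), PCy3·HBF4 (10 mol%), PivOH (30 mol%), K2CO3 (2 equiv), DMA, 110 °C
Reagents that add atoms: none
Why: Zerovalent palladium, formed from Pd(OAc)2 and PCy3, inserts into the carbon–iodine bond of 10, which is weaker and less shielded (one ortho neighbour) than the carbon–bromine bond (two ortho neighbours). Pivalate replaces iodide on the divalent arylpalladium, and the tethered phenol ring is metalated by carboxylate-assisted concerted metalation–deprotonation at a position ortho to the ester oxygen, the only positions the tether can reach. Reductive elimination from the seven-membered diarylpalladacycle forms the C2–ring B bond and thereby closes the six-membered pyranone ring by carbon–carbon bond formation, the ester bond of that ring being already in place. The closest known reaction type is the palladium-catalysed intramolecular direct arylation of aryl 2-halobenzoates to 6H-benzo[c]chromen-6-ones. No stereocentre is created, and the biaryl is held nearly flat by the lactone. Two selectivities are needed: iodide before bromide, secured by bond strength, by crowding and by stopping at full conversion, and the C–H bond para and not ortho to the acetal oxygen, secured by the bulk of the acetal next to the site between the two oxygens. The ester prefers the conformation that keeps the rings apart, which is why 110 °C is needed; the tether still makes the crowded biaryl bond an intramolecular event.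

Step 8
Reactants: 12 4-iodophenol
Product: 13 1-iodo-4-(methoxymethoxy)benzene
Conditions: MOMCl (1.3 equiv), i-Pr2NEt (1.5 equiv), CH2Cl2, 0 °C → rt
Reagents that add atoms: chloromethyl methyl ether, COCCl
Why: Straightforward O-alkylation of a phenol to its methoxymethyl acetal; the aryl iodide is untouched.

Step 9
Reactants: 13 1-iodo-4-(methoxymethoxy)benzene
Product: 14 trimethyl{[4-(methoxymethoxy)phenyl]ethynyl}silane
Conditions: ethynyltrimethylsilane (1.3 equiv), PdCl2(PPh3)2 (2 mol%), CuI (4 mol%), Et3N/THF, rt
Reagents that add atoms: ethynyltrimethylsilane, C#C[Si](C)(C)C
Why: Sonogashira coupling of an aryl iodide, which proceeds at room temperature; the silyl group prevents double coupling.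

Step 10
Reactants: 14 trimethyl{[4-(methoxymethoxy)phenyl]ethynyl}silane
Product: 15 1-ethynyl-4-(methoxymethoxy)benzene
Conditions: K2CO3 (0.2 equiv), MeOH, rt
Reagents that add atoms: none
Why: Base-catalysed methanolysis of the C(sp)–Si bond; the acetal is stable to base.

Step 11
Reactants: 11 7-bromo-8-{[(tert-butyldimethylsilyl)oxy]methyl}-3-(methoxymethoxy)-6H-benzo[c]chromen-6-one; 15 1-ethynyl-4-(methoxymethoxy)benzene
Product: 16 8-{[(tert-butyldimethylsilyl)oxy]methyl}-3-(methoxymethoxy)-7-{[4-(methoxymethoxy)phenyl]ethynyl}-6H-benzo[c]chromen-6-one
Conditions: PdCl2(MeCN)2 (3 mol%), XPhos (9 mol%), Cs2CO3 (2 equiv), MeCN, 80 °C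
Reagents that add atoms: none
Why: Copper-free Sonogashira coupling; the bromide is activated by the ortho lactone carbonyl and the bulky biarylphosphine promotes oxidative addition at the doubly ortho-substituted carbon, while the absence of CuI and of a nucleophilic amine avoids alkyne dimerisation and aminolysis of the aryl ester.

Step 12
Reactants: 16 8-{[(tert-butyldimethylsilyl)oxy]methyl}-3-(methoxymethoxy)-7-{[4-(methoxymethoxy)phenyl]ethynyl}-6H-benzo[c]chromen-6-one; 13 1-iodo-4-(methoxymethoxy)benzene
Product: 19 2'-{hydroxybis[4-(methoxymethoxy)phenyl]methyl}-4'-{[(tert-butyldimethylsilyl)oxy]methyl}-4-(methoxymethoxy)-3'-{[4-(methoxymethoxy)phenyl]ethynyl}biphenyl-2-ol, via [4-(methoxymethoxy)phenyl]lithium 17 (not isolated), via ring-opened aryl ketone 18 (not isolated)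
Conditions: 13 (3.5 equiv), t-BuLi (7 equiv), THF, −78 °C; then 16 in THF, −78 → 0 °C; NH4Cl aq.
Reagents that add atoms: none
Why: Iodine–lithium exchange gives 17; double addition of an aryllithium to a 6H-benzo[c]chromen-6-one then follows the usual course: attack on the flat, accessible lactone carbonyl, expulsion of the ring B phenoxide to give ketone 18, and a second addition to the ketone. The alkyne, the acetals and the alkyl silyl ether do not react with aryllithium at or below 0 °C.

Step 13
Reactants: 19 2'-{hydroxybis[4-(methoxymethoxy)phenyl]methyl}-4'-{[(tert-butyldimethylsilyl)oxy]methyl}-4-(methoxymethoxy)-3'-{[4-(methoxymethoxy)phenyl]ethynyl}biphenyl-2-ol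
Product: 21 selaginellin F, via deprotected triaryl carbinol 20 (not isolated)
Conditions: HCl (3 M aq.), MeOH/THF (1:1), 45 °C, Ar; then NaHCO3 aq. to pH 6–7
Reagents that add atoms: none
Why: Acid-catalysed acetal and silyl ether cleavage with methanol trapping the formaldehyde unit as dimethoxymethane; the carbinol ionises to a triarylmethyl cation stabilised by two para-hydroxyphenyl groups, and on neutralisation loss of a phenolic proton gives the quinone methide (dehydration of a para-hydroxytrityl alcohol to a fuchsone). No stereocentre is formed.

## Compound list

1 | 2-bromo-3-methylbenzoic acid | Cc1cccc(C(=O)O)c1Br | starting material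
2 | 2-bromo-6-iodo-3-methylbenzoic acid | Cc1ccc(I)c(C(=O)O)c1Br | intermediate
3 | 2-bromo-3-(bromomethyl)-6-iodobenzoic acid | BrCc1ccc(I)c(C(=O)O)c1Br | intermediate
4 | 2-bromo-3-(hydroxymethyl)-6-iodobenzoic acid | OCc1ccc(I)c(C(=O)O)c1Br | intermediate
5 | tert-butyldimethylsilyl 2-bromo-3-{[(tert-butyldimethylsilyl)oxy]methyl}-6-iodobenzoate (not isolated) | CC(C)(C)[Si](C)(C)OCc1ccc(I)c(C(=O)O[Si](C)(C)C(C)(C)C)c1Br | intermediate
6 | 2-bromo-3-{[(tert-butyldimethylsilyl)oxy]methyl}-6-iodobenzoic acid | CC(C)(C)[Si](C)(C)OCc1ccc(I)c(C(=O)O)c1Br | intermediate
7 | resorcinol | Oc1cccc(O)c1 | starting material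
8 | 3-(methoxymethoxy)phenol | COCOc1cccc(O)c1 | intermediate
9 | 2-bromo-3-{[(tert-butyldimethylsilyl)oxy]methyl}-6-iodobenzoyl chloride (not isolated) | CC(C)(C)[Si](C)(C)OCc1ccc(I)c(C(Cl)=O)c1Br | intermediate
10 | 3-(methoxymethoxy)phenyl 2-bromo-3-{[(tert-butyldimethylsilyl)oxy]methyl}-6-iodobenzoate | COCOc1cccc(OC(=O)c2c(I)ccc(CO[Si](C)(C)C(C)(C)C)c2Br)c1 | intermediate
11 | 7-bromo-8-{[(tert-butyldimethylsilyl)oxy]methyl}-3-(methoxymethoxy)-6H-benzo[c]chromen-6-one | COCOc1ccc2c(c1)OC(=O)c1c(Br)c(CO[Si](C)(C)C(C)(C)C)ccc12 | intermediate
12 | 4-iodophenol | Oc1ccc(I)cc1 | starting material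
13 | 1-iodo-4-(methoxymethoxy)benzene | COCOc1ccc(I)cc1 | intermediate
14 | trimethyl{[4-(methoxymethoxy)phenyl]ethynyl}silane | COCOc1ccc(cc1)C#C[Si](C)(C)C | intermediate
15 | 1-ethynyl-4-(methoxymethoxy)benzene | COCOc1ccc(cc1)C#C | intermediate
16 | 8-{[(tert-butyldimethylsilyl)oxy]methyl}-3-(methoxymethoxy)-7-{[4-(methoxymethoxy)phenyl]ethynyl}-6H-benzo[c]chromen-6-one | COCOc1ccc2c(c1)OC(=O)c1c(C#Cc3ccc(OCOC)cc3)c(CO[Si](C)(C)C(C)(C)C)ccc12 | intermediate
17 | [4-(methoxymethoxy)phenyl]lithium (not isolated) | [Li]c1ccc(OCOC)cc1 | intermediate
18 | (3-{[(tert-butyldimethylsilyl)oxy]methyl}-6-[2-hydroxy-4-(methoxymethoxy)phenyl]-2-{[4-(methoxymethoxy)phenyl]ethynyl}phenyl)[4-(methoxymethoxy)phenyl]methanone (lithium phenoxide in the flask, drawn as the phenol; not isolated) | COCOc1ccc(cc1)C(=O)c1c(-c2ccc(OCOC)cc2O)ccc(CO[Si](C)(C)C(C)(C)C)c1C#Cc1ccc(OCOC)cc1 | intermediate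
19 | 2'-{hydroxybis[4-(methoxymethoxy)phenyl]methyl}-4'-{[(tert-butyldimethylsilyl)oxy]methyl}-4-(methoxymethoxy)-3'-{[4-(methoxymethoxy)phenyl]ethynyl}biphenyl-2-ol | COCOc1ccc(cc1)C(O)(c1ccc(OCOC)cc1)c1c(-c2ccc(OCOC)cc2O)ccc(CO[Si](C)(C)C(C)(C)C)c1C#Cc1ccc(OCOC)cc1 | intermediate
20 | 2'-[hydroxybis(4-hydroxyphenyl)methyl]-4'-(hydroxymethyl)-3'-[(4-hydroxyphenyl)ethynyl]biphenyl-2,4-diol (not isolated) | OCc1ccc(-c2ccc(O)cc2O)c(C(O)(c2ccc(O)cc2)c2ccc(O)cc2)c1C#Cc1ccc(O)cc1 | intermediate
21 | selaginellin F, 4-[{2',4'-dihydroxy-4-(hydroxymethyl)-3-[(4-hydroxyphenyl)ethynyl]biphenyl-2-yl}(4-hydroxyphenyl)methylidene]cyclohexa-2,5-dien-1-one | O=C1C=CC(=C(c2ccc(O)cc2)c2c(-c3ccc(O)cc3O)ccc(CO)c2C#Cc2ccc(O)cc2)C=C1 | target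

## Step count and least certain steps

Total step count: 13. Longest linear sequence: 9 steps (steps 1, 2, 3, 4, 6, 7, 11, 12, 13, from 1).

**Step 7 (key step).** The most likely failures are arylation at the more acidic C–H between the two oxygens, and slow ring closure caused by the ester conformation. A slow closure gives zerovalent palladium time to insert into the carbon–bromine bond and cause loss of bromine, or lets carbonate and pivalate cleave the aryl ester at 110 °C. A halide scavenger such as Ag2CO3 would be the first adjustment. The fallback changes the order of bond formation. It sets out from 6 and comes back at 11. Compound 17 (from 13) is quenched with B(OiPr)3 and hydrolysed to [4-(methoxymethoxy)phenyl]boronic acid F1. Suzuki–Miyaura coupling of F1 with 6 at the iodide (Pd(PPh3)4, K2CO3, dioxane/H2O, 70 °C) should give 3-bromo-4-{[(tert-butyldimethylsilyl)oxy]methyl}-4'-(methoxymethoxy)biphenyl-2-carboxylic acid F2. Carboxylate-directed dehydrogenative C–H lactonisation of F2 (Pd(OAc)2, PhI(OAc)2, KOAc, N-acetylglycine, t-BuOH, 80 °C) then closes the C–O bond to 11. Ring B in F2 is para-substituted, so its two ortho positions are equivalent and the regiochemistry is fixed by symmetry. The lactonisation runs between divalent and tetravalent palladium, which leaves the bromide alone.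

**Step 13.** The most likely failure is capture of Cm by the ring B ortho hydroxyl under the equilibrating acid conditions, an intramolecular 1,6-addition or cation trapping that closes a six-membered ether. Lesser risks are hydroxymethylation of the resorcinol ring by the formaldehyde unit if trapping by methanol is incomplete, and methyl ether formation at the benzylic alcohol. The fallback accepts the ring closure and reverses it in a separate operation. It sets out from 19 and comes back at 21. The acid treatment is run until closure is complete and the colourless isomer 6,6-bis(4-hydroxyphenyl)-8-(hydroxymethyl)-7-[(4-hydroxyphenyl)ethynyl]-6H-benzo[c]chromen-3-ol F3 is isolated. F3 is then opened in degassed NaOH aq./MeOH, where a para-phenoxide expels the ring B aryloxide as in the opening of phenolphthalein-type leuco forms. The solution is run into a pH 7 phosphate buffer at 0 °C and extracted quickly to give 21.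

**Step 12.** The most likely failure is stalling after the first addition. The ketone stage carries a lithium phenoxide, is electron-rich and is flanked by two ortho substituents, so the second addition may be slow; prolonged warming could then allow carbolithiation of the alkyne. The fallback adds the two aryl groups in separate steps on a neutral ketone. It sets out from 18, isolated after addition of one equivalent of 17 to 16 at −78 °C and a cold quench, and comes back at 21. The phenol of 18 is protected (MOMCl, i-Pr2NEt, CH2Cl2) to give (6-[2,4-bis(methoxymethoxy)phenyl]-3-{[(tert-butyldimethylsilyl)oxy]methyl}-2-{[4-(methoxymethoxy)phenyl]ethynyl}phenyl)[4-(methoxymethoxy)phenyl]methanone F4. Addition of 17 to F4 in THF at −78 → 0 °C should give {6-[2,4-bis(methoxymethoxy)phenyl]-3-{[(tert-butyldimethylsilyl)oxy]methyl}-2-{[4-(methoxymethoxy)phenyl]ethynyl}phenyl}bis[4-(methoxymethoxy)phenyl]methanol F5. F5 is converted into 21 under the conditions of step 13.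

**Step 11.** The most likely failure is slow oxidative addition at the bromide with two ortho neighbours. That would leave the alkyne to oligomerise on palladium and the aryl ester exposed to carbonate at 80 °C. The fallback uses a base-free transmetalation from tin. It sets out from 15 and comes back at 16. Compound 15 is stannylated (Bu3SnOMe, 60 °C, removal of methanol) to tributyl{[4-(methoxymethoxy)phenyl]ethynyl}stannane F6. Stille coupling of F6 with 11 (Pd(PPh3)4, toluene, 100 °C) should give 16.

**Step 1.** The most likely failure is low turnover, because palladation of an electron-poor acid with an ortho bromine is slow and iodide can inhibit the catalyst. The fallback replaces C–H activation by directed metalation. It sets out from 1 and comes back at 2. Compound 1 is converted into tert-butyl 2-bromo-3-methylbenzoate F7 (isobutene, cat. H2SO4, CH2Cl2). Ester-directed magnesiation of F7 at the single ortho C–H with (TMP)2Mg·2LiCl (TMP = 2,2,6,6-tetramethylpiperidide) in THF at 0 °C and an iodine quench should give tert-butyl 2-bromo-6-iodo-3-methylbenzoate F8. Treatment of F8 with CF3CO2H in CH2Cl2 gives 2.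

## Further compounds

F1 | step 7 | [4-(methoxymethoxy)phenyl]boronic acid | COCOc1ccc(cc1)B(O)O
F2 | step 7 | 3-bromo-4-{[(tert-butyldimethylsilyl)oxy]methyl}-4'-(methoxymethoxy)biphenyl-2-carboxylic acid | COCOc1ccc(cc1)-c1ccc(CO[Si](C)(C)C(C)(C)C)c(Br)c1C(=O)O
F3 | step 13 | 6,6-bis(4-hydroxyphenyl)-8-(hydroxymethyl)-7-[(4-hydroxyphenyl)ethynyl]-6H-benzo[c]chromen-3-ol | Oc1ccc(cc1)C1(c2ccc(O)cc2)Oc2cc(O)ccc2-c2ccc(CO)c(C#Cc3ccc(O)cc3)c21
F4 | step 12 | (6-[2,4-bis(methoxymethoxy)phenyl]-3-{[(tert-butyldimethylsilyl)oxy]methyl}-2-{[4-(methoxymethoxy)phenyl]ethynyl}phenyl)[4-(methoxymethoxy)phenyl]methanone | COCOc1ccc(cc1)C(=O)c1c(-c2ccc(OCOC)cc2OCOC)ccc(CO[Si](C)(C)C(C)(C)C)c1C#Cc1ccc(OCOC)cc1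
F5 | step 12 | {6-[2,4-bis(methoxymethoxy)phenyl]-3-{[(tert-butyldimethylsilyl)oxy]methyl}-2-{[4-(methoxymethoxy)phenyl]ethynyl}phenyl}bis[4-(methoxymethoxy)phenyl]methanol | COCOc1ccc(cc1)C(O)(c1ccc(OCOC)cc1)c1c(-c2ccc(OCOC)cc2OCOC)ccc(CO[Si](C)(C)C(C)(C)C)c1C#Cc1ccc(OCOC)cc1
F6 | step 11 | tributyl{[4-(methoxymethoxy)phenyl]ethynyl}stannane | CCCC[Sn](CCCC)(CCCC)C#Cc1ccc(OCOC)cc1
F7 | step 1 | tert-butyl 2-bromo-3-methylbenzoate | Cc1cccc(C(=O)OC(C)(C)C)c1Br
F8 | step 1 | tert-butyl 2-bromo-6-iodo-3-methylbenzoate | Cc1ccc(I)c(C(=O)OC(C)(C)C)c1Br
A1 | alternative 1 | {2-[(4-methoxybenzyl)oxy]-5-[(methoxymethoxy)methyl]-6-{[4-(methoxymethoxy)phenyl]ethynyl}phenyl}bis[4-(methoxymethoxy)phenyl]methanol | COCOCc1ccc(OCc2ccc(OC)cc2)c(C(O)(c2ccc(OCOC)cc2)c2ccc(OCOC)cc2)c1C#Cc1ccc(OCOC)cc1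
A2 | alternative 1 | 2-iodo-3-[(4-methoxybenzyl)oxy]-6-[(methoxymethoxy)methyl]phenyl 4-chlorobenzenesulfonate | COCOCc1ccc(OCc2ccc(OC)cc2)c(I)c1OS(=O)(=O)c1ccc(Cl)cc1
A3 | alternative 1 | bis[4-(methoxymethoxy)phenyl]methanone | COCOc1ccc(cc1)C(=O)c1ccc(OCOC)cc1
A4 | alternative 1 | chloro{[4-(methoxymethoxy)phenyl]ethynyl}magnesium | COCOc1ccc(cc1)C#C[Mg]Cl
A5 | alternative 2 | 4-[2,4-bis(methoxymethoxy)phenyl]-7-[(methoxymethoxy)methyl]-2,3-bis[4-(methoxymethoxy)phenyl]-1H-inden-1-one | COCOCc1ccc(-c2ccc(OCOC)cc2OCOC)c2c1C(=O)C(c1ccc(OCOC)cc1)=C2c1ccc(OCOC)cc1
A6 | alternative 2 | 2-iodo-2',4'-bis(methoxymethoxy)-4-[(methoxymethoxy)methyl]biphenyl-3-carbaldehyde | COCOCc1ccc(-c2ccc(OCOC)cc2OCOC)c(I)c1C=O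
A7 | alternative 2 | 1,2-bis[4-(methoxymethoxy)phenyl]ethyne | COCOc1ccc(cc1)C#Cc1ccc(OCOC)cc1
A8 | alternative 2 | 1-{2',4'-bis(methoxymethoxy)-2-[4-(methoxymethoxy)benzoyl]-4-[(methoxymethoxy)methyl]biphenyl-3-yl}-2-[4-(methoxymethoxy)phenyl]ethane-1,2-dione | COCOCc1ccc(-c2ccc(OCOC)cc2OCOC)c(C(=O)c2ccc(OCOC)cc2)c1C(=O)C(=O)c1ccc(OCOC)cc1
A9 | alternative 3 | 3-(methoxymethoxy)-6H-benzo[c]chromen-6-one fused at C7–C8 to a 1,1-diisopropyl-1,3-dihydro-2,1-oxasilole (silicon on C7, CH2O on C8) | COCOc1ccc2c(c1)OC(=O)c1c3c(ccc12)CO[Si]3(C(C)C)C(C)C
A10 | alternative 3 | 2-ethynyl-5-(methoxymethoxy)phenyl 3-[diisopropyl(prop-2-yn-1-yloxy)silyl]prop-2-ynoate | COCOc1ccc(C#C)c(OC(=O)C#C[Si](OCC#C)(C(C)C)C(C)C)c1
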